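**Plan**

- Retrosynthesis: the 8-O-methoxymethyl group and the C2=C3 unsaturation are removed first (flavonol back to a 3-hydroxychroman-4-one). Then the C3–C4 bond of the pyranone (ring C) is cut to an aryl/alkyl dialdehyde, then the O1–C2 ether bond, then the formyl carbon and the C8a oxygen on ring A.
- Enabling feature: C3 and C4 are neighbouring, oxygen-bearing carbons of ring C, so each can come from a formyl carbon, and a carbene can make one of them nucleophilic.
- Forward: ring A is fully substituted first (Dakin, MOM ether, directed lithiation–hydroxylation, ortho-formylation). The B ring arrives together with C2 and C3 by phenol O-alkylation, a reduction/oxidation pair sets the dialdehyde, and ring C closes last by acyloin cyclisation. Oxidation and MOM removal finish the synthesis.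
- Stereochemistry: the target has no stereocentre. The C2 and C3 centres of the intermediates are racemic and unselected, and both vanish when the ketol is oxidised.

Key step: step 8

Assumption: The target is achiral, so no enantiomer has to be chosen, and all chiral intermediates are handled as racemates or diastereomer mixtures. Methyl 2-bromo-2-(4-methoxyphenyl)acetate is taken as a catalogue compound.

**Route**

Step 1
Reactants: 1 2,3,4-trimethoxybenzaldehyde
Product: 3 2,3,4-trimethoxyphenol, via 2,3,4-trimethoxyphenyl formate 2 (not isolated)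
Conditions: 30% H2O2, cat. H2SO4, MeOH, rt
Reagents that add atoms: hydrogen peroxide, OO
Why: Acid-catalysed Dakin oxidation, in which the ortho- and para-methoxy groups favour aryl migration in the peroxide adduct (Baeyer–Villiger type) and the aryl formate is methanolysed in the same pot.

Step 2
Reactants: 3 2,3,4-trimethoxyphenol
Product: 4 1-(methoxymethoxy)-2,3,4-trimethoxybenzene
Conditions: MOMCl, i-Pr2NEt, CH2Cl2, 0 °C → rt
Reagents that add atoms: chloromethyl methyl ether, COCCl
Why: Standard O-alkylation of a phenol with MOMCl under amine base; the MOM ether is the strongest ortho-director on the ring for step 3 and is removed by mild acid at the end.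

Step 3
Reactants: 4 1-(methoxymethoxy)-2,3,4-trimethoxybenzene
Product: 7 2-(methoxymethoxy)-3,4,5-trimethoxyphenol, via aryllithium 5 (not isolated), via dimethyl arylboronate 6 (not isolated)
Conditions: n-BuLi, TMEDA, THF, −20 → 0 °C; B(OMe)3, −78 °C → rt; then 30% H2O2, aq. NaOH, 0 °C → rt
Reagents that add atoms: hydrogen peroxide, OO (the phenol oxygen); n-butyllithium, [Li]CCCC, and trimethyl borate, COB(OC)OC, leave atoms only in the intermediates 5 and 6
Why: Directed ortho-metalation, in which the chelating OMOM group outranks the methoxy groups so that lithiation occurs at the only position ortho to it, followed by borylation and alkaline peroxide oxidation (C–B to C–O migration).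

Step 4
Reactants: 7 2-(methoxymethoxy)-3,4,5-trimethoxyphenol
Product: 9 2-hydroxy-3-(methoxymethoxy)-4,5,6-trimethoxybenzaldehyde, via salicyl alcohol 8 (not isolated)
Conditions: anhydrous MgCl2, Et3N, (CH2O)n, MeCN, reflux
Reagents that add atoms: formaldehyde (from paraformaldehyde), C=O
Why: Magnesium-mediated ortho-formylation (Casnati–Skattebøl), in which the magnesium phenoxide delivers formaldehyde to the single free ring position, ortho to the hydroxyl, and a second formaldehyde oxidises the salicyl alkoxide by hydride transfer; the basic medium spares the MOM ether.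

Step 5
Reactants: 9 2-hydroxy-3-(methoxymethoxy)-4,5,6-trimethoxybenzaldehyde; 10 methyl 2-bromo-2-(4-methoxyphenyl)acetate (racemic)
Product: 11 methyl 2-[2-formyl-6-(methoxymethoxy)-3,4,5-trimethoxyphenoxy]-2-(4-methoxyphenyl)acetate (racemic)
Conditions: K2CO3, DMF, 0 °C → rt
Reagents that add atoms: none
Why: Williamson ether synthesis by SN2 displacement at a doubly activated (benzylic, α-ester) secondary bromide, a much-used entry to 2-(2-formylphenoxy)-2-arylacetates; carbonate at room temperature should avoid aldol closure of the product.

Step 6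
Reactants: 11 methyl 2-[2-formyl-6-(methoxymethoxy)-3,4,5-trimethoxyphenoxy]-2-(4-methoxyphenyl)acetate
Product: 12 2-[2-(hydroxymethyl)-6-(methoxymethoxy)-3,4,5-trimethoxyphenoxy]-2-(4-methoxyphenyl)ethan-1-ol (racemic)
Conditions: LiAlH4, THF, 0 °C; Fieser work-up
Reagents that add atoms: none
Why: Hydride reduction of both the aryl aldehyde and the ester by LiAlH4, to which the aryl ethers and the MOM acetal are inert.

Step 7
Reactants: 12 2-[2-(hydroxymethyl)-6-(methoxymethoxy)-3,4,5-trimethoxyphenoxy]-2-(4-methoxyphenyl)ethan-1-ol
Product: 13 2-{[1-(4-methoxyphenyl)-2-oxoethyl]oxy}-3-(methoxymethoxy)-4,5,6-trimethoxybenzaldehyde (racemic)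
Conditions: Dess–Martin periodinane (2.6 equiv), NaHCO3, CH2Cl2, 0 °C → rt; filtered through a short neutral pad and used at once
Reagents that add atoms: none
Why: Dess–Martin oxidation of a benzylic and an aliphatic primary alcohol under buffered, non-basic conditions, which are known to deliver enolisable α-aryl and α-oxygenated aldehydes without aldol reaction.

Step 8
Reactants: 13 2-{[1-(4-methoxyphenyl)-2-oxoethyl]oxy}-3-(methoxymethoxy)-4,5,6-trimethoxybenzaldehyde
Product: 14 3-hydroxy-5,6,7-trimethoxy-8-(methoxymethoxy)-2-(4-methoxyphenyl)chroman-4-one (racemic cis/trans mixture)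
Conditions: 2-(pentafluorophenyl)-6,7-dihydro-5H-pyrrolo[2,1-c][1,2,4]triazol-2-ium tetrafluoroborate (20 mol %), i-Pr2NEt (20 mol %), degassed toluene, 0.02 M, rt
Reagents that add atoms: none
Why: The carbene from the triazolium salt adds to a formyl group, and proton transfer gives the Breslow enaminol, an acyl-anion equivalent that attacks the second formyl carbon and forms C3–C4 before the carbene leaves the resulting alkoxide. The closest known reaction is the carbene-catalysed intramolecular crossed benzoin of O-tethered salicylaldehyde carbonyl compounds to 3-hydroxychroman-4-ones, which tolerates electron-rich alkoxybenzaldehydes as donors. The pyranone ring closes in a 6-exo-trig mode. The new carbinol centre at C3 forms without control next to the racemic C2 centre, and both become sp2 in step 9. The step needs ring closure to win over intermolecular acyloin formation, over aldol closure of the enolisable α-aryloxy aldehyde onto the ring formyl group, and over loss of the aryloxide from a Breslow intermediate at the aliphatic formyl group; the ortho ether tether, high dilution and a weak amine base in no larger amount than the catalyst should secure it. Which formyl group acts as donor does not matter, since the regioisomeric ketol would equilibrate through the enediol and give the same dione on oxidation.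

Step 9
Reactants: 14 3-hydroxy-5,6,7-trimethoxy-8-(methoxymethoxy)-2-(4-methoxyphenyl)chroman-4-one
Product: 16 3-hydroxy-5,6,7-trimethoxy-8-(methoxymethoxy)-2-(4-methoxyphenyl)-4H-chromen-4-one, via chromane-3,4-dione 15 (not isolated)
Conditions: Dess–Martin periodinane (1.2 equiv), NaHCO3, CH2Cl2, 0 °C → rt; then cat. Et3N, rt
Reagents that add atoms: none
Why: Dess–Martin oxidation of the α-ketol to the 1,2-dione, whose C2–H is benzylic and flanked by oxygen and carbonyl, so it should enolise at once to the aromatic, hydrogen-bonded 3-hydroxy-γ-pyranone, erasing both C2 and C3 centres.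

Step 10
Reactants: 16 3-hydroxy-5,6,7-trimethoxy-8-(methoxymethoxy)-2-(4-methoxyphenyl)-4H-chromen-4-one
Product: 17 3,8-dihydroxy-5,6,7-trimethoxy-2-(4-methoxyphenyl)-4H-chromen-4-one
Conditions: cat. HCl, MeOH, 50 °C
Reagents that add atoms: none
Why: Acid-catalysed methanolysis of the aryl MOM acetal; the methyl aryl ethers, including the 5-methoxy group next to the carbonyl, and the flavonol core are stable to dilute HCl.

**Compound list**

1 | 2,3,4-trimethoxybenzaldehyde | COc1ccc(C=O)c(OC)c1OC | starting material
2 | 2,3,4-trimethoxyphenyl formate | O=COc1ccc(OC)c(OC)c1OC | intermediate (not isolated)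
3 | 2,3,4-trimethoxyphenol | Oc1ccc(OC)c(OC)c1OC | intermediate
4 | 1-(methoxymethoxy)-2,3,4-trimethoxybenzene | COCOc1ccc(OC)c(OC)c1OC | intermediate
5 | [2-(methoxymethoxy)-3,4,5-trimethoxyphenyl]lithium | [Li]c1cc(OC)c(OC)c(OC)c1OCOC | intermediate (not isolated)
6 | dimethyl [2-(methoxymethoxy)-3,4,5-trimethoxyphenyl]boronate | COB(OC)c1cc(OC)c(OC)c(OC)c1OCOC | intermediate (not isolated)
7 | 2-(methoxymethoxy)-3,4,5-trimethoxyphenol | Oc1cc(OC)c(OC)c(OC)c1OCOC | intermediate
8 | 2-(hydroxymethyl)-6-(methoxymethoxy)-3,4,5-trimethoxyphenol (formed as its magnesium salt) | OCc1c(O)c(OCOC)c(OC)c(OC)c1OC | intermediate (not isolated)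
9 | 2-hydroxy-3-(methoxymethoxy)-4,5,6-trimethoxybenzaldehyde | O=Cc1c(O)c(OCOC)c(OC)c(OC)c1OC | intermediate
10 | methyl 2-bromo-2-(4-methoxyphenyl)acetate (racemic) | COC(=O)C(Br)c1ccc(OC)cc1 | starting material
11 | methyl 2-[2-formyl-6-(methoxymethoxy)-3,4,5-trimethoxyphenoxy]-2-(4-methoxyphenyl)acetate (racemic) | COC(=O)C(Oc1c(C=O)c(OC)c(OC)c(OC)c1OCOC)c1ccc(OC)cc1 | intermediate
12 | 2-[2-(hydroxymethyl)-6-(methoxymethoxy)-3,4,5-trimethoxyphenoxy]-2-(4-methoxyphenyl)ethan-1-ol (racemic) | OCC(Oc1c(CO)c(OC)c(OC)c(OC)c1OCOC)c1ccc(OC)cc1 | intermediate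
13 | 2-{[1-(4-methoxyphenyl)-2-oxoethyl]oxy}-3-(methoxymethoxy)-4,5,6-trimethoxybenzaldehyde (racemic) | O=CC(Oc1c(C=O)c(OC)c(OC)c(OC)c1OCOC)c1ccc(OC)cc1 | intermediate
14 | 3-hydroxy-5,6,7-trimethoxy-8-(methoxymethoxy)-2-(4-methoxyphenyl)chroman-4-one (racemic, cis/trans mixture) | COCOc1c(OC)c(OC)c(OC)c2c1OC(c1ccc(OC)cc1)C(O)C2=O | intermediate
15 | 5,6,7-trimethoxy-8-(methoxymethoxy)-2-(4-methoxyphenyl)chromane-3,4-dione (racemic) | COCOc1c(OC)c(OC)c(OC)c2c1OC(c1ccc(OC)cc1)C(=O)C2=O | intermediate (not isolated)
16 | 3-hydroxy-5,6,7-trimethoxy-8-(methoxymethoxy)-2-(4-methoxyphenyl)-4H-chromen-4-one | COCOc1c(OC)c(OC)c(OC)c2c1oc(-c1ccc(OC)cc1)c(O)c2=O | intermediate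
17 | 3,8-dihydroxy-5,6,7-trimethoxy-2-(4-methoxyphenyl)-4H-chromen-4-one (achiral) | COc1ccc(-c2oc3c(O)c(OC)c(OC)c(OC)c3c(=O)c2O)cc1 | target

**Totals and risks**

Total step count: 10. Longest linear sequence: 10 steps (1 → 17); compound 10 is used as bought.

Steps most likely to fail:

1. Step 8. The Breslow intermediate formed at the aliphatic formyl group may expel the aryloxide (redox isomerisation towards an aryl ester), or base-induced aldol closure of the enolised α-aryloxy aldehyde onto the ring formyl group may outrun the acyloin closure. The fallback makes the same C3–C4 bond reductively. It sets out from 13: SmI2 (2.2 equiv), t-BuOH, THF, −78 °C should give, by intramolecular pinacol coupling, 5,6,7-trimethoxy-8-(methoxymethoxy)-2-(4-methoxyphenyl)chromane-3,4-diol F1. Oxidation of both carbinols (DMSO, (COCl)2, then Et3N, −78 °C → rt) should lead through dione 15 to flavonol 16, where the route is rejoined before step 10.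

2. Step 7. The mono-oxidised hydroxy aldehyde may close to a seven-membered lactol that is over-oxidised to a lactone, or the freshly formed α-aryloxy aldehyde may enolise and undergo aldol closure or decompose on handling. The fallback unveils the two formyl groups without an oxidant and sets out from 11. The ring formyl group is masked (HC(OMe)3, cat. PPTS, MeOH, rt) as methyl 2-[2-(dimethoxymethyl)-6-(methoxymethoxy)-3,4,5-trimethoxyphenoxy]-2-(4-methoxyphenyl)acetate F2. DIBAL-H (1.1 equiv, CH2Cl2, −78 °C) should stop at the chelated tetrahedral stage and give 2-[2-(dimethoxymethyl)-6-(methoxymethoxy)-3,4,5-trimethoxyphenoxy]-2-(4-methoxyphenyl)acetaldehyde F3. Brief treatment with PPTS in wet acetone at rt should hydrolyse the electron-rich aryl acetal while leaving the MOM ether, returning to the route at 13.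

3. Step 5. The hindered, hydrogen-bonded phenoxide may react slowly while the ionisable bromide solvolyses, or the product may undergo carbonate-induced aldol closure. The fallback forms the O1–C2 bond by redox condensation without base and sets out from 9: Mitsunobu reaction with commercial methyl 2-hydroxy-2-(4-methoxyphenyl)acetate (PPh3, DIAD, THF, 0 °C → rt) should give 11 directly, where the route is rejoined; this way makes no new compound (F0).

Further compounds
F1 | step 8 | 5,6,7-trimethoxy-8-(methoxymethoxy)-2-(4-methoxyphenyl)chromane-3,4-diol (racemic diastereomer mixture) | COCOc1c(OC)c(OC)c(OC)c2c1OC(c1ccc(OC)cc1)C(O)C2O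
F2 | step 7 | methyl 2-[2-(dimethoxymethyl)-6-(methoxymethoxy)-3,4,5-trimethoxyphenoxy]-2-(4-methoxyphenyl)acetate (racemic) | COC(=O)C(Oc1c(C(OC)OC)c(OC)c(OC)c(OC)c1OCOC)c1ccc(OC)cc1
F3 | step 7 | 2-[2-(dimethoxymethyl)-6-(methoxymethoxy)-3,4,5-trimethoxyphenoxy]-2-(4-methoxyphenyl)acetaldehyde (racemic) | O=CC(Oc1c(C(OC)OC)c(OC)c(OC)c(OC)c1OCOC)c1ccc(OC)cc1
F0 | step 5 | none | none
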